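## Retrosynthetic overview

1. The 2‑hydroxyacetyl group is carried as a vinyl group (vinyl → 1,2‑diol → benzylic oxidation). The phenol is carried as a TIPS ether and the primary C9‑OH as a TBS ether.
2. The erythro (7R,8S) target comes from the threo (7S,8S) series by Mitsunobu inversion at the benzylic carbinol C7.
3. The C7–C8 bond comes from an Evans syn boron aldol of an (R)‑4‑benzyl‑3‑(aryloxyacetyl)oxazolidinone with O‑TIPS‑vanillin. Reductive removal of the auxiliary gives C9H2OH.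
4. The aryloxyacetyl imide comes from syringaldehyde by O‑alkylation with ethyl bromoacetate, Wittig methylenation, saponification and N‑acylation.
5. No ring is formed: both benzene rings are bought (vanillin, syringaldehyde), and the oxazolidinone is a purchased auxiliary that is cleaved off.

Assumption: the chain is numbered C7 (ArCH–OH), C8 (CH–OAr), C9 (CH2OH); the target is (7R,8S), the erythro isomer (anti in the zigzag drawing), whereas a syn aldol gives the threo series.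

## Route

Step 1
Reactants: 1 vanillin (4‑hydroxy‑3‑methoxybenzaldehyde)
Product: 2 3‑methoxy‑4‑[(triisopropylsilyl)oxy]benzaldehyde
Conditions: TIPSCl, imidazole, DMF, 0 °C → rt
Reagents that add atoms: triisopropylsilyl chloride, CC(C)[Si](Cl)(C(C)C)C(C)C
Why: Imidazole‑promoted silyl ether formation masks the acidic phenol with a group that survives amines, borohydride, Mitsunobu conditions and carbonate/methanol.

Step 2
Reactants: 3 syringaldehyde (4‑hydroxy‑3,5‑dimethoxybenzaldehyde); 4 ethyl bromoacetate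
Product: 5 ethyl 2‑(4‑formyl‑2,6‑dimethoxyphenoxy)acetate
Conditions: K2CO3, DMF, 60 °C
Reagents that add atoms: none
Why: Williamson ether synthesis; the para‑formyl phenoxide forms readily with carbonate and displaces the very reactive α‑bromo ester by SN2.

Step 3
Reactants: 5 ethyl 2‑(4‑formyl‑2,6‑dimethoxyphenoxy)acetate
Product: 6 ethyl 2‑(4‑ethenyl‑2,6‑dimethoxyphenoxy)acetate
Conditions: Ph3PCH3Br (1.15 equiv), KOtBu (1.1 equiv), THF, 0 °C; then 5, −78 °C → rt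
Reagents that add atoms: methyltriphenylphosphonium bromide, C[P+](c1ccccc1)(c1ccccc1)c1ccccc1.[Br-]
Why: Wittig methylenation; the non‑stabilised ylide reacts with the aldehyde far faster than with the ester, and the vinyl group is a latent hydroxyacetyl group that is inert to enolisation and hydride.

Step 4
Reactants: 6 ethyl 2‑(4‑ethenyl‑2,6‑dimethoxyphenoxy)acetate
Product: 7 2‑(4‑ethenyl‑2,6‑dimethoxyphenoxy)acetic acid
Conditions: LiOH·H2O, THF/H2O 3:1, rt; then 1 M HCl to pH 3, 0 °C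
Reagents that add atoms: lithium hydroxide, [Li+].[OH-]
Why: Saponification of an unhindered ethyl ester; the brief cold acidification does not affect the styrene.

Step 5
Reactants: 7 2‑(4‑ethenyl‑2,6‑dimethoxyphenoxy)acetic acid; 8 (R)‑4‑benzyl‑1,3‑oxazolidin‑2‑one
Product: 10 (4R)‑4‑benzyl‑3‑[2‑(4‑ethenyl‑2,6‑dimethoxyphenoxy)acetyl]‑1,3‑oxazolidin‑2‑one, via mixed pivalic anhydride 9 (not isolated)
Conditions: PivCl, Et3N, THF, −20 °C; then 8, LiCl, −20 °C → rt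
Reagents that add atoms: pivaloyl chloride, CC(C)(C)C(=O)Cl (atoms retained only in 9)
Why: N‑acylation of the oxazolidinone through a mixed anhydride; the LiCl/Et3N‑activated auxiliary attacks the unhindered aryloxyacetyl carbonyl and not the pivaloyl carbonyl.

Step 6
Reactants: 10 (4R)‑4‑benzyl‑3‑[2‑(4‑ethenyl‑2,6‑dimethoxyphenoxy)acetyl]‑1,3‑oxazolidin‑2‑one; 2 3‑methoxy‑4‑[(triisopropylsilyl)oxy]benzaldehyde
Product: 13 (4R)‑4‑benzyl‑3‑[(2R,3S)‑2‑(4‑ethenyl‑2,6‑dimethoxyphenoxy)‑3‑hydroxy‑3‑{3‑methoxy‑4‑[(triisopropylsilyl)oxy]phenyl}propanoyl]‑1,3‑oxazolidin‑2‑one, via dibutylboron Z‑enolate 11 (not isolated), via dibutylboron aldolate 12 (not isolated)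
Conditions: Bu2BOTf, iPr2NEt, CH2Cl2, −78 → 0 °C; then 2, −78 → 0 °C; then pH 7 buffer, MeOH, 30% H2O2, 0 °C
Reagents that add atoms: dibutylboron triflate, CCCCB(CCCC)OS(=O)(=O)C(F)(F)F (atoms retained only in 11 and 12)
Why: Evans syn aldol; the Z‑boron enolate reacts through a Zimmerman–Traxler chair with the aldehyde adding to the enolate face opposite the benzyl group of the (R)‑auxiliary, which sets both centres as (2R,3S), the threo series.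

Step 7
Reactants: 13 Evans syn aldol adduct
Product: 14 (1S,2S)‑2‑(4‑ethenyl‑2,6‑dimethoxyphenoxy)‑1‑{3‑methoxy‑4‑[(triisopropylsilyl)oxy]phenyl}propane‑1,3‑diol
Conditions: LiBH4, H2O (1 equiv), THF, 0 °C
Reagents that add atoms: none
Why: Reductive cleavage of the N‑acyl oxazolidinone gives the primary alcohol and releases the auxiliary without touching either stereocentre (C8 stays the same in space; its descriptor becomes S only through a priority change).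

Step 8
Reactants: 14 threo‑1,3‑diol
Product: 15 (1S,2S)‑3‑[(tert‑butyldimethylsilyl)oxy]‑2‑(4‑ethenyl‑2,6‑dimethoxyphenoxy)‑1‑{3‑methoxy‑4‑[(triisopropylsilyl)oxy]phenyl}propan‑1‑ol
Conditions: TBSCl (1.05 equiv), imidazole, CH2Cl2, 0 °C
Reagents that add atoms: tert‑butyldimethylsilyl chloride, CC(C)(C)[Si](C)(C)Cl
Why: Selective silylation; the primary hydroxyl reacts much faster than the hindered secondary benzylic one.

Step 9
Reactants: 15 mono‑TBS threo alcohol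
Product: 16 (1R,2S)‑3‑[(tert‑butyldimethylsilyl)oxy]‑2‑(4‑ethenyl‑2,6‑dimethoxyphenoxy)‑1‑{3‑methoxy‑4‑[(triisopropylsilyl)oxy]phenyl}propyl 4‑nitrobenzoate
Conditions: 4‑O2NC6H4CO2H, PPh3, DIAD (4 equiv each), toluene, 0 °C → rt
Reagents that add atoms: 4‑nitrobenzoic acid, OC(=O)c1ccc(cc1)[N+](=O)[O-]
Why: Mitsunobu esterification; the acidic 4‑nitrobenzoate displaces the alkoxyphosphonium by SN2 with inversion at C7, converting threo (7S,8S) into erythro (7R,8S).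

Step 10
Reactants: 16 erythro 4‑nitrobenzoate
Product: 17 (1R,2S)‑3‑[(tert‑butyldimethylsilyl)oxy]‑2‑[4‑(1,2‑dihydroxyethyl)‑2,6‑dimethoxyphenoxy]‑1‑{3‑methoxy‑4‑[(triisopropylsilyl)oxy]phenyl}propyl 4‑nitrobenzoate, about 1:1 mixture of epimers at the new ArCH(OH) carbon
Conditions: OsO4 (2 mol%), NMO, acetone/H2O 4:1, rt
Reagents that add atoms: N‑methylmorpholine N‑oxide, C[N+]1([O-])CCOCC1; water, O
Why: Upjohn dihydroxylation of the only alkene under neutral conditions that leave the ester and silyl ethers intact; the new carbinol centre is not controlled because it becomes the ketone in step 11.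

Step 11
Reactants: 17 diol (epimer mixture)
Product: 18 (1R,2S)‑3‑[(tert‑butyldimethylsilyl)oxy]‑2‑[4‑(2‑hydroxyacetyl)‑2,6‑dimethoxyphenoxy]‑1‑{3‑methoxy‑4‑[(triisopropylsilyl)oxy]phenyl}propyl 4‑nitrobenzoate
Conditions: DDQ (1.3 equiv), 1,4‑dioxane, rt
Reagents that add atoms: none
Why: DDQ dehydrogenation (benzylic hydride abstraction) oxidises only the alkoxy‑activated secondary benzylic alcohol; the primary alcohol is untouched and C7 is protected as an electron‑poor ester.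

Step 12
Reactants: 18 ketol 4‑nitrobenzoate
Product: 19 1‑[4‑({(1R,2S)‑3‑[(tert‑butyldimethylsilyl)oxy]‑1‑hydroxy‑1‑{3‑methoxy‑4‑[(triisopropylsilyl)oxy]phenyl}propan‑2‑yl}oxy)‑3,5‑dimethoxyphenyl]‑2‑hydroxyethan‑1‑one
Conditions: K2CO3 (0.5 equiv), MeOH/THF, 0 °C, Ar
Reagents that add atoms: none
Why: Base‑catalysed transesterification of the activated 4‑nitrobenzoate by acyl–oxygen cleavage retains C7; the aryl TIPS ether stays on, so no para‑phenoxide can expel the benzylic ester as a quinone methide.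

Step 13
Reactants: 19 bis‑silyl ether
Product: 20 1‑(4‑{[(1R,2S)‑1,3‑dihydroxy‑1‑(4‑hydroxy‑3‑methoxyphenyl)propan‑2‑yl]oxy}‑3,5‑dimethoxyphenyl)‑2‑hydroxyethan‑1‑one (target, CNP0282675.1)
Conditions: TBAF, AcOH (3 equiv each), THF, 0 °C → rt
Reagents that add atoms: none
Why: Fluoride‑mediated desilylation removes the aryl TIPS and primary TBS groups; the acetic acid buffer protects the ketol and avoids acid that could epimerise the p‑hydroxybenzylic carbinol.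

## Compound list

1 | vanillin (4‑hydroxy‑3‑methoxybenzaldehyde) | COc1cc(C=O)ccc1O | starting material
2 | 3‑methoxy‑4‑[(triisopropylsilyl)oxy]benzaldehyde | COc1cc(C=O)ccc1O[Si](C(C)C)(C(C)C)C(C)C | intermediate
3 | syringaldehyde (4‑hydroxy‑3,5‑dimethoxybenzaldehyde) | COc1cc(C=O)cc(OC)c1O | starting material
4 | ethyl bromoacetate | CCOC(=O)CBr | starting material
5 | ethyl 2‑(4‑formyl‑2,6‑dimethoxyphenoxy)acetate | CCOC(=O)COc1c(OC)cc(C=O)cc1OC | intermediate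
6 | ethyl 2‑(4‑ethenyl‑2,6‑dimethoxyphenoxy)acetate | CCOC(=O)COc1c(OC)cc(C=C)cc1OC | intermediate
7 | 2‑(4‑ethenyl‑2,6‑dimethoxyphenoxy)acetic acid | OC(=O)COc1c(OC)cc(C=C)cc1OC | intermediate
8 | (R)‑4‑benzyl‑1,3‑oxazolidin‑2‑one | O=C1N[C@H](Cc2ccccc2)CO1 | starting material
9 | 2‑(4‑ethenyl‑2,6‑dimethoxyphenoxy)acetic pivalic anhydride (not isolated) | CC(C)(C)C(=O)OC(=O)COc1c(OC)cc(C=C)cc1OC | intermediate
10 | (4R)‑4‑benzyl‑3‑[2‑(4‑ethenyl‑2,6‑dimethoxyphenoxy)acetyl]‑1,3‑oxazolidin‑2‑one | C=Cc1cc(OC)c(OCC(=O)N2[C@H](Cc3ccccc3)COC2=O)c(OC)c1 | intermediate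
11 | dibutylboron Z‑enolate of 10, aryloxy group cis to O–B (not isolated) | CCCCB(CCCC)O/C(N1[C@H](Cc2ccccc2)COC1=O)=C\Oc1c(OC)cc(C=C)cc1OC | intermediate
12 | O‑dibutylboron aldolate of 13, (2R,3S) (not isolated) | COc1cc([C@H](OB(CCCC)CCCC)[C@@H](Oc2c(OC)cc(C=C)cc2OC)C(=O)N2[C@H](Cc3ccccc3)COC2=O)ccc1O[Si](C(C)C)(C(C)C)C(C)C | intermediate
13 | (4R)‑4‑benzyl‑3‑[(2R,3S)‑2‑(4‑ethenyl‑2,6‑dimethoxyphenoxy)‑3‑hydroxy‑3‑{3‑methoxy‑4‑[(triisopropylsilyl)oxy]phenyl}propanoyl]‑1,3‑oxazolidin‑2‑one | COc1cc([C@H](O)[C@@H](Oc2c(OC)cc(C=C)cc2OC)C(=O)N2[C@H](Cc3ccccc3)COC2=O)ccc1O[Si](C(C)C)(C(C)C)C(C)C | intermediate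
14 | (1S,2S)‑2‑(4‑ethenyl‑2,6‑dimethoxyphenoxy)‑1‑{3‑methoxy‑4‑[(triisopropylsilyl)oxy]phenyl}propane‑1,3‑diol (threo) | COc1cc([C@H](O)[C@H](CO)Oc2c(OC)cc(C=C)cc2OC)ccc1O[Si](C(C)C)(C(C)C)C(C)C | intermediate
15 | (1S,2S)‑3‑[(tert‑butyldimethylsilyl)oxy]‑2‑(4‑ethenyl‑2,6‑dimethoxyphenoxy)‑1‑{3‑methoxy‑4‑[(triisopropylsilyl)oxy]phenyl}propan‑1‑ol | COc1cc([C@H](O)[C@H](CO[Si](C)(C)C(C)(C)C)Oc2c(OC)cc(C=C)cc2OC)ccc1O[Si](C(C)C)(C(C)C)C(C)C | intermediate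
16 | (1R,2S)‑3‑[(tert‑butyldimethylsilyl)oxy]‑2‑(4‑ethenyl‑2,6‑dimethoxyphenoxy)‑1‑{3‑methoxy‑4‑[(triisopropylsilyl)oxy]phenyl}propyl 4‑nitrobenzoate (erythro) | COc1cc([C@@H](OC(=O)c3ccc([N+](=O)[O-])cc3)[C@H](CO[Si](C)(C)C(C)(C)C)Oc2c(OC)cc(C=C)cc2OC)ccc1O[Si](C(C)C)(C(C)C)C(C)C | intermediate
17 | (1R,2S)‑3‑[(tert‑butyldimethylsilyl)oxy]‑2‑[4‑(1,2‑dihydroxyethyl)‑2,6‑dimethoxyphenoxy]‑1‑{3‑methoxy‑4‑[(triisopropylsilyl)oxy]phenyl}propyl 4‑nitrobenzoate, epimer mixture at ArCH(OH) | COc1cc([C@@H](OC(=O)c3ccc([N+](=O)[O-])cc3)[C@H](CO[Si](C)(C)C(C)(C)C)Oc2c(OC)cc(C(O)CO)cc2OC)ccc1O[Si](C(C)C)(C(C)C)C(C)C | intermediate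
18 | (1R,2S)‑3‑[(tert‑butyldimethylsilyl)oxy]‑2‑[4‑(2‑hydroxyacetyl)‑2,6‑dimethoxyphenoxy]‑1‑{3‑methoxy‑4‑[(triisopropylsilyl)oxy]phenyl}propyl 4‑nitrobenzoate | COc1cc([C@@H](OC(=O)c3ccc([N+](=O)[O-])cc3)[C@H](CO[Si](C)(C)C(C)(C)C)Oc2c(OC)cc(C(=O)CO)cc2OC)ccc1O[Si](C(C)C)(C(C)C)C(C)C | intermediate
19 | 1‑[4‑({(1R,2S)‑3‑[(tert‑butyldimethylsilyl)oxy]‑1‑hydroxy‑1‑{3‑methoxy‑4‑[(triisopropylsilyl)oxy]phenyl}propan‑2‑yl}oxy)‑3,5‑dimethoxyphenyl]‑2‑hydroxyethan‑1‑one | COc1cc([C@@H](O)[C@H](CO[Si](C)(C)C(C)(C)C)Oc2c(OC)cc(C(=O)CO)cc2OC)ccc1O[Si](C(C)C)(C(C)C)C(C)C | intermediate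
20 | 1‑(4‑{[(1R,2S)‑1,3‑dihydroxy‑1‑(4‑hydroxy‑3‑methoxyphenyl)propan‑2‑yl]oxy}‑3,5‑dimethoxyphenyl)‑2‑hydroxyethan‑1‑one | COc1cc([C@@H](O)[C@H](CO)Oc2c(OC)cc(C(=O)CO)cc2OC)ccc1O | target

## Totals and risks

Total step count: 13.
Longest linear sequence: 12 steps (steps 2–13, from syringaldehyde); step 1 is a one‑step side branch.

Three steps most likely to fail:

Step 6 (aldol). The electron‑rich, weakly electrophilic aldehyde 2 and the bulky 2,6‑dimethoxyphenoxy enolate may give low conversion or eroded selectivity. The fallback replaces the boron/oxazolidinone system by a titanium thioimide aldol. It sets out from acid 7, which is coupled (EDC, DMAP, CH2Cl2) with commercial (R)‑4‑benzyl‑1,3‑thiazolidine‑2‑thione to give (4R)‑4‑benzyl‑3‑[2‑(4‑ethenyl‑2,6‑dimethoxyphenoxy)acetyl]‑1,3‑thiazolidine‑2‑thione F1. Its more reactive chlorotitanium enolate (TiCl4, iPr2NEt, N‑methylpyrrolidinone, CH2Cl2, −78 → 0 °C) adds to 2 in the Evans‑syn sense to give the (2R,3S) adduct (4R)‑4‑benzyl‑3‑[(2R,3S)‑2‑(4‑ethenyl‑2,6‑dimethoxyphenoxy)‑3‑hydroxy‑3‑{3‑methoxy‑4‑[(triisopropylsilyl)oxy]phenyl}propanoyl]‑1,3‑thiazolidine‑2‑thione F2. NaBH4 in THF/EtOH cleaves the very labile thioimide, and the route is rejoined at diol 14.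

Step 9 (Mitsunobu). The hindered, electron‑rich benzylic carbinol may eliminate to the enol ether or partly ionise, which would erode the inversion. The fallback sets C7 by substrate‑controlled reduction instead of SN2. It sets out from 15, which is oxidised (Dess–Martin periodinane, NaHCO3, CH2Cl2) to (2S)‑3‑[(tert‑butyldimethylsilyl)oxy]‑2‑(4‑ethenyl‑2,6‑dimethoxyphenoxy)‑1‑{3‑methoxy‑4‑[(triisopropylsilyl)oxy]phenyl}propan‑1‑one F3. Chelation‑controlled reduction (Zn(BH4)2, Et2O, −30 °C) should favour the erythro alcohol (1R,2S)‑3‑[(tert‑butyldimethylsilyl)oxy]‑2‑(4‑ethenyl‑2,6‑dimethoxyphenoxy)‑1‑{3‑methoxy‑4‑[(triisopropylsilyl)oxy]phenyl}propan‑1‑ol F4, although aryl ethers chelate weakly, so the ratio is uncertain. The minor threo isomer is 15 itself and is recycled. Acylation of F4 with 4‑nitrobenzoyl chloride (pyridine, DMAP) rejoins the route at 16.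

Step 11 (DDQ oxidation). The twisted 4‑alkoxy group may slow hydride abstraction, and over‑oxidation is possible. The fallback also keeps the ketol protected during the basic methanolysis of step 12. It sets out from 17, whose primary hydroxyl is silylated (TBSCl, imidazole, CH2Cl2, 0 °C) to give (1R,2S)‑3‑[(tert‑butyldimethylsilyl)oxy]‑2‑[4‑(2‑[(tert‑butyldimethylsilyl)oxy]‑1‑hydroxyethyl)‑2,6‑dimethoxyphenoxy]‑1‑{3‑methoxy‑4‑[(triisopropylsilyl)oxy]phenyl}propyl 4‑nitrobenzoate F5. Dess–Martin oxidation of the remaining secondary alcohol gives the silyloxy ketone (1R,2S)‑3‑[(tert‑butyldimethylsilyl)oxy]‑2‑[4‑(2‑[(tert‑butyldimethylsilyl)oxy]acetyl)‑2,6‑dimethoxyphenoxy]‑1‑{3‑methoxy‑4‑[(triisopropylsilyl)oxy]phenyl}propyl 4‑nitrobenzoate F6. K2CO3/MeOH at 0 °C removes the ester to give 2‑[(tert‑butyldimethylsilyl)oxy]‑1‑[4‑({(1R,2S)‑3‑[(tert‑butyldimethylsilyl)oxy]‑1‑hydroxy‑1‑{3‑methoxy‑4‑[(triisopropylsilyl)oxy]phenyl}propan‑2‑yl}oxy)‑3,5‑dimethoxyphenyl]ethan‑1‑one F7. TBAF/AcOH in THF then removes all three silyl groups, and the route is rejoined at the target 20.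

## Further compounds

F1 | step 6 | (4R)‑4‑benzyl‑3‑[2‑(4‑ethenyl‑2,6‑dimethoxyphenoxy)acetyl]‑1,3‑thiazolidine‑2‑thione | C=Cc1cc(OC)c(OCC(=O)N2[C@H](Cc3ccccc3)CSC2=S)c(OC)c1
F2 | step 6 | (4R)‑4‑benzyl‑3‑[(2R,3S)‑2‑(4‑ethenyl‑2,6‑dimethoxyphenoxy)‑3‑hydroxy‑3‑{3‑methoxy‑4‑[(triisopropylsilyl)oxy]phenyl}propanoyl]‑1,3‑thiazolidine‑2‑thione | COc1cc([C@H](O)[C@@H](Oc2c(OC)cc(C=C)cc2OC)C(=O)N2[C@H](Cc3ccccc3)CSC2=S)ccc1O[Si](C(C)C)(C(C)C)C(C)C
F3 | step 9 | (2S)‑3‑[(tert‑butyldimethylsilyl)oxy]‑2‑(4‑ethenyl‑2,6‑dimethoxyphenoxy)‑1‑{3‑methoxy‑4‑[(triisopropylsilyl)oxy]phenyl}propan‑1‑one | COc1cc(C(=O)[C@H](CO[Si](C)(C)C(C)(C)C)Oc2c(OC)cc(C=C)cc2OC)ccc1O[Si](C(C)C)(C(C)C)C(C)C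
F4 | step 9 | (1R,2S)‑3‑[(tert‑butyldimethylsilyl)oxy]‑2‑(4‑ethenyl‑2,6‑dimethoxyphenoxy)‑1‑{3‑methoxy‑4‑[(triisopropylsilyl)oxy]phenyl}propan‑1‑ol | COc1cc([C@@H](O)[C@H](CO[Si](C)(C)C(C)(C)C)Oc2c(OC)cc(C=C)cc2OC)ccc1O[Si](C(C)C)(C(C)C)C(C)C
F5 | step 11 | (1R,2S)‑3‑[(tert‑butyldimethylsilyl)oxy]‑2‑[4‑(2‑[(tert‑butyldimethylsilyl)oxy]‑1‑hydroxyethyl)‑2,6‑dimethoxyphenoxy]‑1‑{3‑methoxy‑4‑[(triisopropylsilyl)oxy]phenyl}propyl 4‑nitrobenzoate (epimer mixture at ArCH(OH)) | COc1cc([C@@H](OC(=O)c3ccc([N+](=O)[O-])cc3)[C@H](CO[Si](C)(C)C(C)(C)C)Oc2c(OC)cc(C(O)CO[Si](C)(C)C(C)(C)C)cc2OC)ccc1O[Si](C(C)C)(C(C)C)C(C)C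
F6 | step 11 | (1R,2S)‑3‑[(tert‑butyldimethylsilyl)oxy]‑2‑[4‑(2‑[(tert‑butyldimethylsilyl)oxy]acetyl)‑2,6‑dimethoxyphenoxy]‑1‑{3‑methoxy‑4‑[(triisopropylsilyl)oxy]phenyl}propyl 4‑nitrobenzoate | COc1cc([C@@H](OC(=O)c3ccc([N+](=O)[O-])cc3)[C@H](CO[Si](C)(C)C(C)(C)C)Oc2c(OC)cc(C(=O)CO[Si](C)(C)C(C)(C)C)cc2OC)ccc1O[Si](C(C)C)(C(C)C)C(C)C
F7 | step 11 | 2‑[(tert‑butyldimethylsilyl)oxy]‑1‑[4‑({(1R,2S)‑3‑[(tert‑butyldimethylsilyl)oxy]‑1‑hydroxy‑1‑{3‑methoxy‑4‑[(triisopropylsilyl)oxy]phenyl}propan‑2‑yl}oxy)‑3,5‑dimethoxyphenyl]ethan‑1‑one | COc1cc([C@@H](O)[C@H](CO[Si](C)(C)C(C)(C)C)Oc2c(OC)cc(C(=O)CO[Si](C)(C)C(C)(C)C)cc2OC)ccc1O[Si](C(C)C)(C(C)C)C(C)C
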